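**Plan** (oxolane numbering: O1, C2 aryl, C3 CH2OH, C4 benzyl, C5 H2)
- Retrosynthesis: the benzylic C–OH and the C7–aryl bond of the guaiacylmethyl arm are cut first, back to a cis-fused γ-lactone (temporary ring C4–C(=O)–O–CH2–C3). Then the extra bridgehead ester is added back. Then the oxolane is cut at O1–C2 and C4–C5, which removes O1 and C5H2 as formaldehyde and leaves a cyclopropane spanning C2–C3–C4.
- Enabling feature: C2 carries the electron-rich 3,4,5-trimethoxyphenyl ring and stands 1,3 to C4, and C5 is an unsubstituted CH2 between O1 and C4. With two esters on C4 (one is the future benzylic carbon C7), the C2–C4 bond is the donor–acceptor bond of a cyclopropane.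
- Forward: Sonogashira coupling joins the aryl ring to the C3 chain; Lindlar reduction gives the Z-alkene; asymmetric cyclopropanation builds the three-membered ring; (3+2) cycloaddition with formaldehyde builds the oxolane; desilylation closes the lactone; dealkoxycarbonylation, reduction, aryl Grignard opening and hydrogenolysis finish the benzyl arm.
- Stereochemistry: C3 and the cyclopropane aryl carbon come from the catalyst-controlled, stereospecific cyclopropanation of the Z-alkene. C2 is set by inversion in the cycloaddition (cis-cyclopropane gives 2,3-trans). C4 is set by the cis ring fusion of the lactone.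

Key step: step 4

Assumption: compounds 2, 5 and 13 are taken as purchasable, and formaldehyde 7 is dosed as paraformaldehyde, which the Lewis acid cracks to the monomer.

**Step 1**
Reactants: 1 5-iodo-1,2,3-trimethoxybenzene; 2 tert-butyldiphenyl(prop-2-yn-1-yloxy)silane
Product: 3 tert-butyldiphenyl{[3-(3,4,5-trimethoxyphenyl)prop-2-yn-1-yl]oxy}silane
Conditions: Pd(PPh3)2Cl2 (2 mol%), CuI (4 mol%), Et3N, THF, rt
Reagents that add atoms: none
Why: Sonogashira coupling of an aryl iodide with a terminal alkyne should proceed at room temperature, and the silyl ether is inert to it.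

**Step 2**
Reactants: 3 tert-butyldiphenyl{[3-(3,4,5-trimethoxyphenyl)prop-2-yn-1-yl]oxy}silane
Product: 4 (Z)-tert-butyldiphenyl{[3-(3,4,5-trimethoxyphenyl)prop-2-en-1-yl]oxy}silane
Conditions: H2 (1 atm), Lindlar catalyst, quinoline, EtOAc, rt
Reagents that add atoms: none
Why: Lindlar semihydrogenation adds H2 syn on the poisoned palladium surface and should stop at the Z-alkene, whose geometry later becomes the cis relationship on the cyclopropane.

**Step 3**
Reactants: 4 (Z)-tert-butyldiphenyl{[3-(3,4,5-trimethoxyphenyl)prop-2-en-1-yl]oxy}silane; 5 dimethyl 2-(phenyl-λ3-iodanylidene)malonate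
Product: 6 dimethyl (2R,3R)-2-{[(tert-butyldiphenylsilyl)oxy]methyl}-3-(3,4,5-trimethoxyphenyl)cyclopropane-1,1-dicarboxylate (cis)
Conditions: Cu(MeCN)4PF6 (10 mol%), chiral side-arm bis(oxazoline) ligand (12 mol%, antipode that gives the 2R,3R product), 4 Å MS, PhMe, 0 °C
Reagents that add atoms: none
Why: Copper-carbene cyclopropanation with a malonate iodonium ylide is concerted and stereospecific, so the Z-alkene should give the cis-cyclopropane, and the chiral bis(oxazoline) ligand selects the alkene face and thereby sets both stereocentres.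

**Step 4**
Reactants: 6 dimethyl (2R,3R)-2-{[(tert-butyldiphenylsilyl)oxy]methyl}-3-(3,4,5-trimethoxyphenyl)cyclopropane-1,1-dicarboxylate; 7 formaldehyde (as paraformaldehyde)
Product: 8 dimethyl (4R,5S)-4-{[(tert-butyldiphenylsilyl)oxy]methyl}-5-(3,4,5-trimethoxyphenyl)dihydrofuran-3,3(2H)-dicarboxylate
Conditions: (CH2O)n (5 equiv), Sn(OTf)2 (10 mol%), 4 Å MS, CH2Cl2, 0 °C→rt
Reagents that add atoms: none
Why: Sn(OTf)2 chelates the geminal diester and polarises the bond between the aryl-bearing donor carbon and the malonyl acceptor carbon; the formaldehyde oxygen attacks the benzylic carbon from the rear of that bond (SN2-like, inversion) and the resulting malonate enolate then attacks the O-alkylated formaldehyde oxocarbenium carbon, so O1–C2 and C5–C4 form in one operation with release of ring strain. The closest known reaction type is the Lewis-acid-catalysed (3+2) cycloaddition of aldehydes with 2-aryl-3-alkylcyclopropane-1,1-diesters to give tetrahydrofurans. The one ring that closes, the oxolane, does so by an intramolecular aldol-type 5-(enolexo)-endo-trig attack of the enolate carbon on the CH2=O+ unit. The one new stereocentre, the O-bearing benzylic carbon, is controlled by the configuration of the cyclopropane carbon through inversion: because aryl and CH2OSi are cis on the three-membered ring they should end up trans on the oxolane, while the CH2OSi-bearing carbon is a spectator and the formaldehyde carbon is not stereogenic. The step needs regioselective cleavage of the aryl–malonyl bond and stereospecificity over ionisation; the first is secured because only the 3,4,5-trimethoxyphenyl carbon can stabilise positive charge, the second by a mild catalytic Lewis acid at low temperature with an aryl donor of only moderate strength. A leak through the open zwitterion should still favour the same 2,3-trans product on steric grounds.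

**Step 5**
Reactants: 8 dimethyl (4R,5S)-4-{[(tert-butyldiphenylsilyl)oxy]methyl}-5-(3,4,5-trimethoxyphenyl)dihydrofuran-3,3(2H)-dicarboxylate
Product: 10 methyl (3aR,4S,6aR)-1-oxo-4-(3,4,5-trimethoxyphenyl)tetrahydro-1H,3H-furo[3,4-c]furan-6a(6H)-carboxylate (cis-fused lactone ester), via hydroxy diester 9 (not isolated)
Conditions: TBAF (1.2 equiv), THF, 0 °C→rt; aqueous work-up
Reagents that add atoms: none
Why: Fluoride desilylation frees the alkoxide, which should lactonise at once onto the only ester it can reach, the one cis to it, so the cis-fused γ-lactone differentiates the two esters and fixes the quaternary centre.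

**Step 6**
Reactants: 10 methyl (3aR,4S,6aR)-1-oxo-4-(3,4,5-trimethoxyphenyl)tetrahydro-1H,3H-furo[3,4-c]furan-6a(6H)-carboxylate
Product: 11 (3aR,4S,6aR)-4-(3,4,5-trimethoxyphenyl)tetrahydro-1H,3H-furo[3,4-c]furan-1-one
Conditions: LiCl (3 equiv), H2O (2 equiv), DMSO, 140 °C
Reagents that add atoms: none
Why: Krapcho dealkoxycarbonylation (chloride attack on the methyl group, loss of CO2, protonation of the lactone enolate) should remove the activating ester, and the bridgehead can only be protonated to the cis-fused bicycle, which keeps the lactone carbonyl (future C7) cis to the CH2O arm on C3.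

**Step 7**
Reactants: 11 (3aR,4S,6aR)-4-(3,4,5-trimethoxyphenyl)tetrahydro-1H,3H-furo[3,4-c]furan-1-one
Product: 12 (3aR,4S,6aR)-4-(3,4,5-trimethoxyphenyl)hexahydrofuro[3,4-c]furan-1-ol (lactol; anomer mixture)
Conditions: DIBAL-H (1.1 equiv), CH2Cl2, −78 °C; Rochelle salt work-up
Reagents that add atoms: none
Why: Partial reduction of a γ-lactone with DIBAL-H at −78 °C should stop at the aluminium hemiacetal and give the lactol without touching the aryl ethers or the oxolane.

**Step 8**
Reactants: 12 (3aR,4S,6aR)-4-(3,4,5-trimethoxyphenyl)hexahydrofuro[3,4-c]furan-1-ol; 13 1-(benzyloxy)-4-bromo-2-methoxybenzene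
Product: 15 [(2S,3R,4R)-4-{[4-(benzyloxy)-3-methoxyphenyl](hydroxy)methyl}-2-(3,4,5-trimethoxyphenyl)oxolan-3-yl]methanol (carbinol epimers), via arylmagnesium bromide 14 (not isolated)
Conditions: 13, Mg, THF, rt (3 equiv of 14); then 12, THF, 0 °C→rt; aqueous work-up
Reagents that add atoms: none
Why: In this Grignard addition to a lactol the first equivalent deprotonates the hemiacetal and the second adds to the open hydroxy aldehyde faster than enolisation, so C4 should be retained; the new carbinol centre forms unselectively but is removed in the next step.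

**Step 9**
Reactants: 15 [(2S,3R,4R)-4-{[4-(benzyloxy)-3-methoxyphenyl](hydroxy)methyl}-2-(3,4,5-trimethoxyphenyl)oxolan-3-yl]methanol
Product: 17 4-{[(3R,4R,5S)-4-(hydroxymethyl)-5-(3,4,5-trimethoxyphenyl)oxolan-3-yl]methyl}-2-methoxyphenol, via phenolic triol 16 (not isolated)
Conditions: H2 (1 atm), 10% Pd/C, EtOH, rt
Reagents that add atoms: none
Why: Hydrogenolysis of the benzyl ether frees the para-phenol, which turns the neighbouring carbinol into a p-hydroxybenzylic alcohol that should be hydrogenolysed readily, whereas the ring benzylic C–O bond on the non-phenolic trimethoxyphenyl side reacts far more slowly, so no stereocentre is touched.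

**Compound list**
1 | 5-iodo-1,2,3-trimethoxybenzene | COc1cc(I)cc(OC)c1OC | starting material
2 | tert-butyldiphenyl(prop-2-yn-1-yloxy)silane | C#CCO[Si](c1ccccc1)(c1ccccc1)C(C)(C)C | starting material
3 | tert-butyldiphenyl{[3-(3,4,5-trimethoxyphenyl)prop-2-yn-1-yl]oxy}silane | COc1cc(C#CCO[Si](c2ccccc2)(c2ccccc2)C(C)(C)C)cc(OC)c1OC | intermediate
4 | (Z)-tert-butyldiphenyl{[3-(3,4,5-trimethoxyphenyl)prop-2-en-1-yl]oxy}silane | COc1cc(/C=C\CO[Si](c2ccccc2)(c2ccccc2)C(C)(C)C)cc(OC)c1OC | intermediate
5 | dimethyl 2-(phenyl-λ3-iodanylidene)malonate | COC(=O)[C-]([I+]c1ccccc1)C(=O)OC | starting material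
6 | dimethyl (2R,3R)-2-{[(tert-butyldiphenylsilyl)oxy]methyl}-3-(3,4,5-trimethoxyphenyl)cyclopropane-1,1-dicarboxylate | COC(=O)C1(C(=O)OC)[C@H](CO[Si](c2ccccc2)(c2ccccc2)C(C)(C)C)[C@@H]1c1cc(OC)c(OC)c(OC)c1 | intermediate
7 | formaldehyde (as paraformaldehyde) | C=O | starting material
8 | dimethyl (4R,5S)-4-{[(tert-butyldiphenylsilyl)oxy]methyl}-5-(3,4,5-trimethoxyphenyl)dihydrofuran-3,3(2H)-dicarboxylate | COC(=O)C1(C(=O)OC)CO[C@H](c2cc(OC)c(OC)c(OC)c2)[C@H]1CO[Si](c1ccccc1)(c1ccccc1)C(C)(C)C | intermediate
9 | dimethyl (4R,5S)-4-(hydroxymethyl)-5-(3,4,5-trimethoxyphenyl)dihydrofuran-3,3(2H)-dicarboxylate | COC(=O)C1(C(=O)OC)CO[C@H](c2cc(OC)c(OC)c(OC)c2)[C@H]1CO | intermediate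
10 | methyl (3aR,4S,6aR)-1-oxo-4-(3,4,5-trimethoxyphenyl)tetrahydro-1H,3H-furo[3,4-c]furan-6a(6H)-carboxylate | COC(=O)[C@]12CO[C@H](c3cc(OC)c(OC)c(OC)c3)[C@H]1COC2=O | intermediate
11 | (3aR,4S,6aR)-4-(3,4,5-trimethoxyphenyl)tetrahydro-1H,3H-furo[3,4-c]furan-1-one | [C@H]12CO[C@H](c3cc(OC)c(OC)c(OC)c3)[C@H]1COC2=O | intermediate
12 | (3aR,4S,6aR)-4-(3,4,5-trimethoxyphenyl)hexahydrofuro[3,4-c]furan-1-ol | [C@H]12CO[C@H](c3cc(OC)c(OC)c(OC)c3)[C@H]1COC2O | intermediate
13 | 1-(benzyloxy)-4-bromo-2-methoxybenzene | COc1cc(Br)ccc1OCc1ccccc1 | starting material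
14 | [4-(benzyloxy)-3-methoxyphenyl]magnesium bromide | COc1cc([Mg]Br)ccc1OCc1ccccc1 | intermediate
15 | [(2S,3R,4R)-4-{[4-(benzyloxy)-3-methoxyphenyl](hydroxy)methyl}-2-(3,4,5-trimethoxyphenyl)oxolan-3-yl]methanol | COc1cc(C(O)[C@H]2CO[C@H](c3cc(OC)c(OC)c(OC)c3)[C@H]2CO)ccc1OCc1ccccc1 | intermediate
16 | 4-{hydroxy[(3R,4R,5S)-4-(hydroxymethyl)-5-(3,4,5-trimethoxyphenyl)oxolan-3-yl]methyl}-2-methoxyphenol | COc1cc(C(O)[C@H]2CO[C@H](c3cc(OC)c(OC)c(OC)c3)[C@H]2CO)ccc1O | intermediate
17 | 4-{[(3R,4R,5S)-4-(hydroxymethyl)-5-(3,4,5-trimethoxyphenyl)oxolan-3-yl]methyl}-2-methoxyphenol | COc1cc(C[C@H]2CO[C@H](c3cc(OC)c(OC)c(OC)c3)[C@H]2CO)ccc1O | target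

**Totals**
Total step count: 9. Longest linear sequence: 9 steps (from 1 and 2 to 17).

**Steps most likely to fail**

Step 4. Formaldehyde is a weakly nucleophilic, oligomerising partner. Ring opening may therefore be slower than Lewis-acid epimerisation of the cis-cyclopropane at the aryl carbon, which would erode stereospecificity. Two formaldehyde units may also be incorporated, or the electron-rich ring may be hydroxymethylated. The fallback sets out from 6 and comes back at 8, replacing the cycloaddition by a stepwise sequence. Lewis-acid-catalysed ring opening of 6 with methanol (Cu(OTf)2, MeOH, CH2Cl2) should give, with inversion, dimethyl 2-[(2R,3S)-1-[(tert-butyldiphenylsilyl)oxy]-3-methoxy-3-(3,4,5-trimethoxyphenyl)propan-2-yl]malonate F1. Hydroxymethylation of its malonate C–H with aqueous formaldehyde and K2CO3 in THF should give dimethyl 2-(hydroxymethyl)-2-[(2R,3S)-1-[(tert-butyldiphenylsilyl)oxy]-3-methoxy-3-(3,4,5-trimethoxyphenyl)propan-2-yl]malonate F2. Catalytic BF3·OEt2 in CH2Cl2 at low temperature should then ionise the benzylic methyl ether, and the primary alcohol should capture the cation to close the oxolane to 8. Under these reversible conditions the 2,3-trans isomer is expected to be favoured whatever the configuration of the benzylic carbon.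

Step 3. The chiral copper carbene may discriminate poorly between the faces of a Z-alkene that carries a bulky allylic silyl ether, and ylide decomposition may outrun cyclopropanation. The fallback sets out from 4 and comes back at 6, taking enantiopurity from resolution instead of catalysis. The same ylide 5 is decomposed with achiral Rh2(esp)2 in CH2Cl2; this concerted transfer keeps the cis geometry and should give 6 as the racemate with its antipode dimethyl (2S,3S)-2-{[(tert-butyldiphenylsilyl)oxy]methyl}-3-(3,4,5-trimethoxyphenyl)cyclopropane-1,1-dicarboxylate F3. The two are separated by preparative chromatography on a chiral stationary phase; 6 re-enters the route and F3 is set aside.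

Step 9. The ring benzylic C–O bond may be hydrogenolysed in competition (over-reduction to the ring-opened diol), or the reaction may stall at triol 16. The fallback sets out from 15 and comes back at 17, activating the carbinol as an ester. Acetylation (Ac2O, pyridine, DMAP) should give {(2S,3R,4R)-4-[acetoxy(4-(benzyloxy)-3-methoxyphenyl)methyl]-2-(3,4,5-trimethoxyphenyl)oxolan-3-yl}methyl acetate F4. Its benzylic acetate and benzyl ether should be cleaved quickly under neutral hydrogenolysis (H2, Pd/C, EtOAc, short contact) to give [(2S,3R,4R)-4-(4-hydroxy-3-methoxybenzyl)-2-(3,4,5-trimethoxyphenyl)oxolan-3-yl]methyl acetate F5. Methanolysis with K2CO3 in MeOH then gives 17.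

**Further compounds**
F1 | step 4 | dimethyl 2-[(2R,3S)-1-[(tert-butyldiphenylsilyl)oxy]-3-methoxy-3-(3,4,5-trimethoxyphenyl)propan-2-yl]malonate | COC(=O)C(C(=O)OC)[C@H](CO[Si](c1ccccc1)(c1ccccc1)C(C)(C)C)[C@H](OC)c1cc(OC)c(OC)c(OC)c1
F2 | step 4 | dimethyl 2-(hydroxymethyl)-2-[(2R,3S)-1-[(tert-butyldiphenylsilyl)oxy]-3-methoxy-3-(3,4,5-trimethoxyphenyl)propan-2-yl]malonate | COC(=O)C(CO)(C(=O)OC)[C@H](CO[Si](c1ccccc1)(c1ccccc1)C(C)(C)C)[C@H](OC)c1cc(OC)c(OC)c(OC)c1
F3 | step 3 | dimethyl (2S,3S)-2-{[(tert-butyldiphenylsilyl)oxy]methyl}-3-(3,4,5-trimethoxyphenyl)cyclopropane-1,1-dicarboxylate | COC(=O)C1(C(=O)OC)[C@@H](CO[Si](c2ccccc2)(c2ccccc2)C(C)(C)C)[C@H]1c1cc(OC)c(OC)c(OC)c1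
F4 | step 9 | {(2S,3R,4R)-4-[acetoxy(4-(benzyloxy)-3-methoxyphenyl)methyl]-2-(3,4,5-trimethoxyphenyl)oxolan-3-yl}methyl acetate | COc1cc(C(OC(C)=O)[C@H]2CO[C@H](c3cc(OC)c(OC)c(OC)c3)[C@H]2COC(C)=O)ccc1OCc1ccccc1
F5 | step 9 | [(2S,3R,4R)-4-(4-hydroxy-3-methoxybenzyl)-2-(3,4,5-trimethoxyphenyl)oxolan-3-yl]methyl acetate | COc1cc(C[C@H]2CO[C@H](c3cc(OC)c(OC)c(OC)c3)[C@H]2COC(C)=O)ccc1O
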